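The cyclohexane ring is closed by a Diels–Alder reaction that forms C1–C6 and C4–C5 at once (bisabolane numbering: ring C1–C6, oxygen on C2 and C5, side chain C7–C11 on C6). It exploits the C5–C6–C7–C8–C9 chain of the target: bonding the C9 carbonyl carbon to C5 folds this chain into (R)-4-methylcyclopent-2-enone, whose C5=C6 bond is the dienophile for 2-silyloxy-3-methylbuta-1,3-diene (C1–C4, oxygen on C2). One operation builds the ring, sets C6 anti to the C7 methyl and fixes the 1,4-dioxygen pattern. Baeyer–Villiger cleavage of the temporary cyclopentanone later returns the C5–O bond and a C9 lactone that accepts the isobutenyl group.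

Key step: step 3

Numbering used for every compound: C1 = ring CH2 between C2 and C6; C2 = ring carbon that ends as CH–OAc; C3 = ring CH–CH3; C4 = ring CH2; C5 = ring carbon that ends as CH–O-angeloyl; C6 = ring CH bearing the side chain; C7 = CH(CH3); C8 = CH2; C9 = carbon that ends as CH–OAc; C10=C11 = isobutenyl alkene.
Remark: compounds 7, 8, 11, 13 and 14 are carried as mixtures of C3 epimers, because C3 is set only by the equilibration in step 8.

Step 1
Reactants: 1 (R)-4-(tert-butyldimethylsilyloxy)cyclopent-2-en-1-one
Product: 3 (R)-4-methylcyclopent-2-en-1-one, via trans-3-methyl-4-silyloxycyclopentanone 2 (not isolated)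
Conditions: Me2CuLi (from CuI + 2 MeLi), Et2O, −78 °C; AcOH quench; then DBU, CH2Cl2, 0 °C → rt
Reagents that add atoms: lithium dimethylcuprate, [Li+].C[Cu-]C
Why: Conjugate addition of the lithium dialkylcuprate anti to the C4 silyloxy group, then E1cB β-elimination of silanolate from the β-silyloxy ketone; the methyl-bearing carbon, set trans to the departing OTBS group, becomes the (R) stereocentre that ends as C7.

Step 2
Reactants: 4 3-methylbut-3-en-2-one
Product: 5 tert-butyldimethyl[(3-methylbuta-1,3-dien-2-yl)oxy]silane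
Conditions: TBSOTf, Et3N, Et2O, 0 °C
Reagents that add atoms: tert-butyldimethylsilyl triflate, CC(C)(C)[Si](C)(C)OS(=O)(=O)C(F)(F)F
Why: Soft enolisation and O-silylation; only the methyl group of 4 can be deprotonated, so the cross-conjugated 2-silyloxydiene should form as the single regioisomer with no stereocentre.

Step 3
Reactants: 3 (R)-4-methylcyclopent-2-en-1-one; 5 tert-butyldimethyl[(3-methylbuta-1,3-dien-2-yl)oxy]silane
Product: 6 (3R,3aS,7aS)-5-(tert-butyldimethylsilyloxy)-3,6-dimethyl-2,3,3a,4,7,7a-hexahydro-1H-inden-1-one (cis-fused)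
Conditions: EtAlCl2 (0.2 equiv), 5 (1.5 equiv), CH2Cl2, −78 → −30 °C; Et3N, then aq. NaHCO3
Reagents that add atoms: none
Why: Lewis-acid-catalysed normal-demand Diels–Alder reaction: EtAlCl2 on the carbonyl of 3 lowers the enone LUMO and the diene adds in a concerted, asynchronous [4+2] step in which the C1–C6 bond is the more advanced and C4–C5 completes in the same transition state. The closure is a suprafacial–suprafacial cycloaddition that makes the six-membered carbocycle C1–C6 as its silyl enol ether, cis-fused to the cyclopentanone. C6 is controlled by the C7 methyl group of 3, which shields one face of the enone so that the diene bonds anti to it; C5 follows from suprafacial addition to the cis alkene (cis ring fusion) and is inverted on purpose in step 7. The step needs regio- and facial selectivity: the silyloxy group on C2 puts the largest HOMO coefficient on the C1 terminus, which pairs with the enone β-carbon C6 and places C2–O para to C5, while the unsubstituted diene termini leave no endo/exo question. The closest known reaction type is the alkylaluminium-chloride-promoted cycloaddition of 2-silyloxybutadienes with cyclopent-2-enones.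

Step 4
Reactants: 6 cis-fused silyl enol ether
Product: 7 (3R,3aS,7aS)-3,6-dimethyloctahydroindene-1,5-dione 5-(ethylene ketal) (cis-fused; both C3 epimers)
Conditions: ethylene glycol (1.5 equiv), PPTS (0.1 equiv), benzene, 4 Å MS, rt → 50 °C
Reagents that add atoms: ethylene glycol, OCCO
Why: Acid-catalysed transketalisation of the enol ether (protonation at C3, capture of the oxocarbenium ion by the diol, loss of silanol) should give the dioxolane at C2, while the cyclopentanone beside the ring-fusion methine ketalises much more slowly and is left free; C3 forms as an epimer mixture that step 8 corrects.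

Step 5
Reactants: 7 keto ketal
Product: 8 (4R,4aS,8aS)-4,7-dimethyloctahydro-2H-chromene-2,6-dione 6-(ethylene ketal) (cis-fused δ-lactone; both C3 epimers)
Conditions: mCPBA, NaHCO3 (solid buffer), CH2Cl2, rt
Reagents that add atoms: mCPBA, OOC(=O)c1cccc(Cl)c1
Why: Baeyer–Villiger oxidation in which the more substituted α-carbon (C5, the ring-fusion methine) migrates in preference to the C8 methylene with retention, giving the C5–O bond and leaving C9 as the lactone carbonyl; the buffered peracid should not touch the dioxolane.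

Step 6
Reactants: 8 δ-lactone; 9 1-bromo-2-methylprop-1-ene
Product: 11 (6R)-6-[(8S,9S)-8-hydroxy-6-methyl-1,4-dioxaspiro[4.5]decan-9-yl]-2-methylhept-2-en-4-one (C5–OH cis to the C6 side chain; both C3 epimers), via 2-methylprop-1-enyllithium 10 (not isolated)
Conditions: 9, t-BuLi (2 equiv per 9), Et2O, −78 °C; then 8, THF, −78 °C; AcOH quench
Reagents that add atoms: none
Why: Mono-addition of an alkenyllithium to a lactone: the tetrahedral lithium lactolate is stable at −78 °C and opens only on protonation, so the δ-hydroxy enone should form without over-addition and without touching a stereocentre.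

Step 7
Reactants: 11 δ-hydroxy enone; 12 angelic acid ((Z)-2-methylbut-2-enoic acid)
Product: 13 (8R,9S)-6-methyl-9-[(2R)-6-methyl-4-oxohept-5-en-2-yl]-1,4-dioxaspiro[4.5]decan-8-yl (Z)-2-methylbut-2-enoate (both C3 epimers)
Conditions: PPh3, DIAD, toluene, 0 °C → rt
Reagents that add atoms: none
Why: Mitsunobu esterification: SN2 displacement of the C5 oxyphosphonium by angelate inverts C5, placing the ester trans to the C6 side chain, and the neutral conditions should keep the Z geometry of the angeloyl group.

Step 8
Reactants: 13 angelate enone ketal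
Product: 15 (1R,2S,5S)-5-methyl-2-[(2R)-6-methyl-4-oxohept-5-en-2-yl]-4-oxocyclohexyl (Z)-2-methylbut-2-enoate, via C3-epimeric diketone 14 (not isolated)
Conditions: TsOH·H2O (0.1 equiv), acetone/H2O (10:1), 40 °C
Reagents that add atoms: water, O
Why: Acid-catalysed ketal hydrolysis; the same acid enolises the C2 ketone, so C3 should equilibrate (thermodynamic control) to the epimer in which the C3 methyl, the C5 ester and the C6 side chain are all equatorial.

Step 9
Reactants: 15 diketone
Product: 16 (1R,2S,4R,5S)-4-hydroxy-5-methyl-2-[(2R)-6-methyl-4-oxohept-5-en-2-yl]cyclohexyl (Z)-2-methylbut-2-enoate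
Conditions: LiBH(s-Bu)3 (1.05 equiv), THF, −78 °C; AcOH quench
Reagents that add atoms: none
Why: Reduction with a bulky trialkylborohydride: equatorial attack on the 2-methylcyclohexanone-type C2 ketone should give the axial alcohol cis to the C3 methyl, and at −78 °C the saturated ketone reacts ahead of the β,β-disubstituted enone and the esters.

Step 10
Reactants: 16 hydroxy enone
Product: 17 (1R,2S,4R,5S)-4-hydroxy-2-[(2R,4R)-4-hydroxy-6-methylhept-5-en-2-yl]-5-methylcyclohexyl (Z)-2-methylbut-2-enoate
Conditions: (S)-2-methyl-CBS-oxazaborolidine (0.3 equiv), catecholborane (2.5 equiv), toluene, −78 °C; MeOH, aq. NaHCO3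
Reagents that add atoms: none
Why: Corey–Bakshi–Shibata reduction: the (S)-oxazaborolidine treats the alkenyl group as the large substituent and should deliver hydride to the face that gives the (R)-allylic alcohol at C9 (catalyst control), while catecholborane leaves the alkenes and the angelate alone.

Step 11
Reactants: 17 diol
Product: 18 (1R,2S,4R,5S)-4-acetoxy-2-[(2R,4R)-4-acetoxy-6-methylhept-5-en-2-yl]-5-methylcyclohexyl (Z)-2-methylbut-2-enoate
Conditions: Ac2O, DMAP (cat.), pyridine, CH2Cl2, rt
Reagents that add atoms: acetic anhydride, CC(=O)OC(C)=O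
Why: DMAP-catalysed acylation of the two secondary alcohols (C2 and C9) affects no stereocentre and should leave the angelate intact, giving the target.

Compound list
1 | (R)-4-(tert-butyldimethylsilyloxy)cyclopent-2-en-1-one | O=C1C=C[C@H](O[Si](C)(C)C(C)(C)C)C1 | starting material
2 | (3R,4R)-4-(tert-butyldimethylsilyloxy)-3-methylcyclopentan-1-one (trans; not isolated) | O=C1C[C@@H](C)[C@H](O[Si](C)(C)C(C)(C)C)C1 | intermediate
3 | (R)-4-methylcyclopent-2-en-1-one | O=C1C=C[C@H](C)C1 | intermediate
4 | 3-methylbut-3-en-2-one | CC(=O)C(C)=C | starting material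
5 | tert-butyldimethyl[(3-methylbuta-1,3-dien-2-yl)oxy]silane | C=C(O[Si](C)(C)C(C)(C)C)C(C)=C | intermediate
6 | (3R,3aS,7aS)-5-(tert-butyldimethylsilyloxy)-3,6-dimethyl-2,3,3a,4,7,7a-hexahydro-1H-inden-1-one (cis-fused) | [C@@H]12CC(C)=C(O[Si](C)(C)C(C)(C)C)C[C@H]2[C@H](C)CC1=O | intermediate
7 | (3R,3aS,7aS)-3,6-dimethyloctahydroindene-1,5-dione 5-(ethylene ketal) (cis-fused; C3 epimers) | [C@@H]12CC(C)C3(OCCO3)C[C@H]2[C@H](C)CC1=O | intermediate
8 | (4R,4aS,8aS)-4,7-dimethyloctahydro-2H-chromene-2,6-dione 6-(ethylene ketal) (cis-fused; C3 epimers) | O1[C@H]2CC(C)C3(OCCO3)C[C@H]2[C@H](C)CC1=O | intermediate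
9 | 1-bromo-2-methylprop-1-ene | BrC=C(C)C | starting material
10 | 2-methylprop-1-enyllithium (not isolated) | [Li]C=C(C)C | intermediate
11 | (6R)-6-[(8S,9S)-8-hydroxy-6-methyl-1,4-dioxaspiro[4.5]decan-9-yl]-2-methylhept-2-en-4-one (C3 epimers) | O[C@H]1CC(C)C2(OCCO2)C[C@H]1[C@H](C)CC(=O)C=C(C)C | intermediate
12 | angelic acid, (Z)-2-methylbut-2-enoic acid | C/C=C(/C)C(=O)O | starting material
13 | (8R,9S)-6-methyl-9-[(2R)-6-methyl-4-oxohept-5-en-2-yl]-1,4-dioxaspiro[4.5]decan-8-yl (Z)-2-methylbut-2-enoate (C3 epimers) | C/C=C(/C)C(=O)O[C@@H]1CC(C)C2(OCCO2)C[C@H]1[C@H](C)CC(=O)C=C(C)C | intermediate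
14 | (1R,2S)-5-methyl-2-[(2R)-6-methyl-4-oxohept-5-en-2-yl]-4-oxocyclohexyl (Z)-2-methylbut-2-enoate (C3 epimers; not isolated) | C/C=C(/C)C(=O)O[C@@H]1CC(C)C(=O)C[C@H]1[C@H](C)CC(=O)C=C(C)C | intermediate
15 | (1R,2S,5S)-5-methyl-2-[(2R)-6-methyl-4-oxohept-5-en-2-yl]-4-oxocyclohexyl (Z)-2-methylbut-2-enoate | C/C=C(/C)C(=O)O[C@@H]1C[C@H](C)C(=O)C[C@H]1[C@H](C)CC(=O)C=C(C)C | intermediate
16 | (1R,2S,4R,5S)-4-hydroxy-5-methyl-2-[(2R)-6-methyl-4-oxohept-5-en-2-yl]cyclohexyl (Z)-2-methylbut-2-enoate | C/C=C(/C)C(=O)O[C@@H]1C[C@H](C)[C@H](O)C[C@H]1[C@H](C)CC(=O)C=C(C)C | intermediate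
17 | (1R,2S,4R,5S)-4-hydroxy-2-[(2R,4R)-4-hydroxy-6-methylhept-5-en-2-yl]-5-methylcyclohexyl (Z)-2-methylbut-2-enoate | C/C=C(/C)C(=O)O[C@@H]1C[C@H](C)[C@H](O)C[C@H]1[C@H](C)C[C@H](C=C(C)C)O | intermediate
18 | (1R,2S,4R,5S)-4-acetoxy-2-[(2R,4R)-4-acetoxy-6-methylhept-5-en-2-yl]-5-methylcyclohexyl (Z)-2-methylbut-2-enoate | C/C=C(/C)C(=O)O[C@@H]1C[C@H](C)[C@H](OC(C)=O)C[C@H]1[C@H](C)C[C@H](C=C(C)C)OC(C)=O | target

Total step count: 11
Longest linear sequence: 10 steps (step 1, then steps 3 to 11)

Steps most likely to fail

Step 7. What may go wrong: E2 elimination of the axial C5 oxyphosphonium (anti-periplanar axial hydrogens on C4 and C6) may outrun the SN2 inversion, or the angeloyl group may isomerise from Z to E under phosphine. Fallback: setting out from 11, the C5 alcohol would be oxidised with Dess–Martin periodinane to the C5 ketone F1, whose C6 centre stays with the side chain equatorial. NaBH4 in MeOH at −78 °C should then reduce this cyclohexanone ahead of the conjugated enone by axial hydride delivery, giving the equatorial 5-epi-alcohol F2. Yamaguchi esterification of F2 with 12 (2,4,6-trichlorobenzoyl chloride, Et3N, then DMAP, toluene) proceeds with retention and comes back to the route at 13.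

Step 3. What may go wrong: Lewis-acid-induced cleavage or oligomerisation of the silyloxydiene may compete, or the small C7 methyl may give poor facial discrimination. Fallback: setting out from 3 and 4, an anionic double Michael annulation replaces the cycloaddition. LiN(i-Pr)2 in THF at −78 °C would convert 4 into lithium 3-methylbuta-1,3-dien-2-olate F3, which adds to 3 anti to the methyl group to give the open-chain Michael adduct F4 as its enolate. On warming this closes by intramolecular Michael addition to the cis-fused bicyclic diketone F5. Selective ketalisation of the cyclohexanone of F5 (ethylene glycol, PPTS, benzene, Dean–Stark) comes back to the route at 7.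

Step 10. What may go wrong: poor facial selectivity of hydride delivery at C9, because the catalyst must tell a CH2R group from the isobutenyl group. Fallback: setting out from 16, Luche reduction (NaBH4, CeCl3·7H2O, MeOH, −40 °C) would give both C9 epimers without catalyst control. These are diastereomers and would be separated by chromatography into 17 and the (9S)-epimeric diol F6. F6 would be recycled by selective allylic oxidation with MnO2 back to 16, and the route continues from 17.

Further compounds
F1 | step 7 | (6R)-2-methyl-6-[(9S)-6-methyl-8-oxo-1,4-dioxaspiro[4.5]decan-9-yl]hept-2-en-4-one (C3 epimers) | O=C1CC(C)C2(OCCO2)C[C@H]1[C@H](C)CC(=O)C=C(C)C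
F2 | step 7 | (6R)-6-[(8R,9S)-8-hydroxy-6-methyl-1,4-dioxaspiro[4.5]decan-9-yl]-2-methylhept-2-en-4-one (C3 epimers) | O[C@@H]1CC(C)C2(OCCO2)C[C@H]1[C@H](C)CC(=O)C=C(C)C
F3 | step 3 | lithium 3-methylbuta-1,3-dien-2-olate | [Li]OC(=C)C(C)=C
F4 | step 3 | (3R,4S)-3-methyl-4-(3-methyl-2-oxobut-3-en-1-yl)cyclopentan-1-one | C=C(C)C(=O)C[C@H]1[C@H](C)CC(=O)C1
F5 | step 3 | (3R,3aS,7aS)-3,6-dimethyloctahydroindene-1,5-dione (cis-fused; C3 epimers) | [C@@H]12CC(C)C(=O)C[C@H]2[C@H](C)CC1=O
F6 | step 10 | (1R,2S,4R,5S)-4-hydroxy-2-[(2R,4S)-4-hydroxy-6-methylhept-5-en-2-yl]-5-methylcyclohexyl (Z)-2-methylbut-2-enoate | C/C=C(/C)C(=O)O[C@@H]1C[C@H](C)[C@H](O)C[C@H]1[C@H](C)C[C@@H](C=C(C)C)O
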